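Assumption: all-E geranylgeraniol (annatto-derived, sold in bulk) is taken as a cheap commercial starting material; cyclized compounds carry labdane numbering, compound 1 carries geranylgeraniol numbering.

## Retrosynthetic overview

1. The whole C20 skeleton is bought as all-E geranylgeraniol 1. A cyclase-mediated protonation, bicyclization and water capture gives, via C8 cation 2, labd-13E-ene-8α,15-diol 3; acetylation of the primary alcohol gives target 4.
2. Disconnections, read back from the target: the C15–O acetyl bond; then C8–OH, C9–C10, C4–C5 and C3–H, all in one cationic cascade.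
3. Ring order: ring A (C4–C5 bond) first, ring B (C9–C10 bond) second; the cascade is stopped there by water at C8.
4. All four stereocentres (C5, C8, C9, C10) come from that one step; the 13E olefin is carried over from 1. A squalene–hopene cyclase stands in for the biosynthetic labdenol diphosphate synthase, so no diphosphate has to be put on or taken off.

## Route

Step 1
Reactants: 1 (2E,6E,10E)-geranylgeraniol
Product: 3 labd-13E-ene-8α,15-diol, via 15-hydroxylabd-13E-en-8-yl cation 2 (not isolated)
Conditions: recombinant AacSHC (squalene–hopene cyclase of Alicyclobacillus acidocaldarius, UniProt P33247; wild type first, then a Phe365/Tyr420 variant panel), citric acid/trisodium citrate buffer pH 6.0, 2-hydroxypropyl-β-cyclodextrin, 50 °C, 48 h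
Reagents that add atoms: water, O
Why: Proposed new method: Asp376 of the cyclase protonates the terminal C14=C15 olefin of 1 held in an all-chair fold, and the 10,11- and 6,7-olefins add anti (ring A, then ring B) to give tertiary cation 2; ring C closure is disfavoured because the remaining olefin is inductively deactivated by its allylic oxygen and, in a C20 substrate, is not clamped in the half-empty, water-accessible lower cavity, so water adds to C8 on the α (equatorial) face, anti to the new C9–C10 bond and away from the axial C10 methyl; chair–chair folding of the E olefins fixes the trans ring fusion and the 8α-OH/9β-side-chain relationship, and the enzyme fixes the absolute sense (5S,8R,9R,10S, as in rings A and B of hopene and in its (−)-ambrox product); reaction type: proton-initiated cationic polyene (Stork–Eschenmoser) bicyclization with hydrative termination; closest known reactions: this enzyme's cyclization of homofarnesol to (−)-ambrox and of farnesol and geranylgeraniol to drimane and labdane alcohols, its native water capture giving hopan-22-ol, and the labd-13-en-8-ol diphosphate synthase reaction of the biosynthesis; the new element is steering termination to water at the bicyclic stage, for which mutation of the aromatic residues flanking the ring B cation (Phe365, Tyr420, known to arrest squalene at the bicyclic stage) is the handle.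

Step 2
Reactants: 3 labd-13E-ene-8α,15-diol
Product: 4 8α-hydroxylabd-13E-en-15-yl acetate (target)
Conditions: Ac2O (1.2 equiv), pyridine, 0 °C to rt, 4 h
Reagents that add atoms: acetic anhydride, CC(=O)OC(C)=O
Why: O-acetylation (nucleophilic acyl substitution) is selective for the unhindered primary allylic alcohol, the hindered tertiary C8 alcohol being inert to Ac2O/pyridine without an acyl-transfer catalyst (as are the tertiary alcohols of sclareol); no stereocentre or olefin is touched.

## Compound list

1 | (2E,6E,10E)-geranylgeraniol, (2E,6E,10E)-3,7,11,15-tetramethylhexadeca-2,6,10,14-tetraen-1-ol | CC(C)=CCC/C(C)=C/CC/C(C)=C/CC/C(C)=C/CO | starting material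
2 | 15-hydroxylabd-13E-en-8-yl cation (5S,9S,10R; enzyme-bound tertiary carbocation) | OC/C=C(\C)CC[C@@H]1[C@@]2(C)CCCC(C)(C)[C@@H]2CC[C+]1C | intermediate
3 | labd-13E-ene-8α,15-diol, (1R,2R,4aS,8aS)-1-[(3E)-5-hydroxy-3-methylpent-3-en-1-yl]-2,5,5,8a-tetramethyldecahydronaphthalen-2-ol | OC/C=C(\C)CC[C@@H]1[C@@]2(C)CCCC(C)(C)[C@@H]2CC[C@@]1(C)O | intermediate
4 | 8α-hydroxylabd-13E-en-15-yl acetate, (2E)-5-[(1R,2R,4aS,8aS)-2-hydroxy-2,5,5,8a-tetramethyldecahydronaphthalen-1-yl]-3-methylpent-2-en-1-yl acetate (CNP0268033.1) | CC(=O)OC/C=C(\C)CC[C@@H]1[C@@]2(C)CCCC(C)(C)[C@@H]2CC[C@@]1(C)O | target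

## Step count and risk

Total step count: 2. Longest linear sequence: 2.

Steps most likely to fail: the route has only two steps, so both are ranked and there is no third.

1. Step 1 (the main risk). Water capture at C8 may lose to deprotonation (labda-8(17),13- and labda-7,13-dien-15-ols) or to ring C closure, and conversion of a C20 alcohol may be low; stereocontrol is not the weak point. The diol is far more polar than the dienol by-products, so even a modest share is isolable. Fallback (sets out from 1, comes back at 3): hand the cyclization to the enzyme that nature uses for this very skeleton, with its native substrate. MsCl, LiCl and 2,4,6-collidine in DMF at 0 °C convert 1, through (2E,6E,10E)-geranylgeranyl methanesulfonate F1 formed and displaced in the flask, into (2E,6E,10E)-geranylgeranyl chloride F2. Tris(tetrabutylammonium) hydrogen diphosphate in MeCN, then exchange to the ammonium form, gives (2E,6E,10E)-geranylgeranyl diphosphate F3. Recombinant labd-13-en-8-ol diphosphate synthase (for example the Salvia sclarea enzyme) with MgCl2 at pH 7.5 and 30 °C cyclizes F3 through 15-diphosphooxylabd-13E-en-8-yl cation F4 to labd-13E-en-8α-ol-15-yl diphosphate F5. Alkaline phosphatase added to the same pot cleaves F5 through labd-13E-en-8α-ol-15-yl phosphate F6 to diol 3, and step 2 follows unchanged.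

2. Step 2 (low risk). Over-acetylation is unlikely; the hazards are acid-promoted loss of the tertiary alcohol during work-up or on silica, and handling losses of the polar diol. Fallback (sets out from 1, comes back at 4): acetylate before cyclizing. Ac2O in pyridine turns 1 into (2E,6E,10E)-geranylgeranyl acetate F7, and the cyclase treatment of step 1 then takes F7 through 15-acetoxylabd-13E-en-8-yl cation F8 straight to 4. The ester deactivates the 13,14-olefin more strongly than the free alcohol does, which should favour the stop at ring B. The cyclase must be used as a purified or heat-treated preparation so that host esterases do not cleave the acetate.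

## Further compounds

F1 | step 1 | (2E,6E,10E)-geranylgeranyl methanesulfonate | CC(C)=CCC/C(C)=C/CC/C(C)=C/CC/C(C)=C/COS(C)(=O)=O
F2 | step 1 | (2E,6E,10E)-geranylgeranyl chloride | CC(C)=CCC/C(C)=C/CC/C(C)=C/CC/C(C)=C/CCl
F3 | step 1 | (2E,6E,10E)-geranylgeranyl diphosphate (handled as its ammonium salt) | CC(C)=CCC/C(C)=C/CC/C(C)=C/CC/C(C)=C/COP(=O)(O)OP(=O)(O)O
F4 | step 1 | 15-diphosphooxylabd-13E-en-8-yl cation (5S,9S,10R) | OP(=O)(O)OP(=O)(O)OC/C=C(\C)CC[C@@H]1[C@@]2(C)CCCC(C)(C)[C@@H]2CC[C+]1C
F5 | step 1 | labd-13E-en-8α-ol-15-yl diphosphate (5S,8R,9R,10S) | OP(=O)(O)OP(=O)(O)OC/C=C(\C)CC[C@@H]1[C@@]2(C)CCCC(C)(C)[C@@H]2CC[C@@]1(C)O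
F6 | step 1 | labd-13E-en-8α-ol-15-yl phosphate (5S,8R,9R,10S) | OP(=O)(O)OC/C=C(\C)CC[C@@H]1[C@@]2(C)CCCC(C)(C)[C@@H]2CC[C@@]1(C)O
F7 | step 2 | (2E,6E,10E)-geranylgeranyl acetate | CC(C)=CCC/C(C)=C/CC/C(C)=C/CC/C(C)=C/COC(C)=O
F8 | step 2 | 15-acetoxylabd-13E-en-8-yl cation (5S,9S,10R) | CC(=O)OC/C=C(\C)CC[C@@H]1[C@@]2(C)CCCC(C)(C)[C@@H]2CC[C+]1C
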